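Late in the earlier runs J creeps: the south run goes from 3.5 % at 4.00 h to 5.2 % at 12.0 h, and the north-west run from 2.2 % at 4.00 h to 2.9 % at 12.0 h. So we reckon from that late state and work back.

| flask | D | X | remark | time |
|---|---|---|---|---|
| south | 0.078 M | 0.028 M | run made earlier |  |
| north-west | 0.12 M | 0.028 M | run made earlier |  |
| flask | 0.056 M | 0.0280 M |  | 20 h |

| run | time / h | J / % |
|---|---|---|
| south | 1.00 | 1.4 |
| south | 1.50 | 2.0 |
| south | 2.50 | 2.5 |
| south | 4.00 | 3.5 |
| south | 8.00 | 4.0 |
| south | 12.0 | 5.2 |
| north-west | 0.833 | 0.7 |
| north-west | 2.50 | 1.3 |
| north-west | 4.00 | 2.2 |
| north-west | 6.00 | 2.1 |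
| north-west | 10.0 | 2.6 |
| north-west | 12.0 | 2.9 |

(readings scatter by 0.3 percentage points)

- the analysis behind the earlier runs scatters by 0.3 percentage points, standard deviation
- steps that have been proposed: D + X <-> G + L; L + X <-> G + J; J + X <-> G + E; J + X -> Z

- equivalents of X to D, everything else as given, that leave most J at 20 h
- the amount of J then, in percent of the D charged
- the amount of J with the amounts as given

Write j, l and d for J, L and D as fractions of the D charged, and e for the equivalents of X. In the first instants we expect X, the limiting reagent with less charged than D, to go onto D, giving L and G while j is small. In the middle, two L trade into D and J, which is the second step taken forward with the first step taken backwards. Late, that trade should come near balance. Counting every X as bound and leaving E and Z out, l is e less two j, and d is one less l less j. The last readings then give 0.554 for the south run and 0.751 for the north-west run, both readings with their scatter, and the mean is 0.652. We carry this swap ratio, j times d over l squared.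

For the flask, e is 0.500. We guess j at 10.0 %, take l as the root of j times d over the ratio, and set j to half of e less l. That gives 9.84 %, and a second round gives 9.98 %. This is our figure for J in the flask, reckoned as at balance. The ratio is silent on E and Z, so we give no best charge of our own.

The forecast put the best charge at 2.5 equiv with 35 % of J, and J as charged at 8 %, below our figure, and said: “This is a long extrapolation, since E and Z are not constrained by the data.”

The flask gives 7.47 % of J as charged, less than we reckoned, and 10.6 % at the best charge of 1.02 equiv.

    D + X ⇌ G + L (K = 3.90, k = 7.60 /M/min)
    L + X ⇌ G + J (K = 3.80, k = 0.260 /M/min)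
    J + X ⇌ G + E (K = 0.220, k = 0.350 /M/min)
    J + X → Z (k = 0.120 /M/min)

The flask has not come to rest at 20.0 h. Ten times the time takes J from 7.47 % to 2.26 %, and Z from 2.52 % to 10.1 %. Our ratio, applied to the L and D the flask holds at these two times, gives 5.26 % and 1.57 %, so it falls as J does while standing lower than J at both.

On the neighbour flask with 0.0070 M of X, the ratio gives 1.17 %, then 0.761 %, then 0.891 % for J. That flask gives 0.603 %, less than the last of these, with L at 10.9 %.

The runs are calculated for an exercise, and the scatter is random.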